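**Remark on the chemistry:** the target has no stereocentre; compounds 11, 16 and 18 carry transient stereocentres and are taken as racemates or diastereomer mixtures, and the enol ethers 12 and 13 as geometry mixtures.

## Analysis of the target

Mallopallidol is a methylene-bridged dimer of two phloroglucinol-derived rings. Ring A is a hexasubstituted benzene carrying an isobutyryl group at C1', hydroxyls at C2' and C6', the CH2 bridge at C3', a methoxy group at C4' and a methyl group at C5'. Ring B is the benzene ring of a 5,7-dihydroxy-2,2,6-trimethylchroman-4-one (ring C is the pyranone) and carries the bridge at C8. There is no stereocentre, so the whole problem is regiochemistry on two fully substituted arenes. The sensitive elements are the diarylmethane between two electron-rich rings (prone to retro-Friedel–Crafts cleavage in strong acid), the air-sensitive polyphenol, and ring C, which can open by retro-oxa-Michael reaction and reclose with C6 and C8 interchanged. The difficulty is that six phenolic oxygens are present, exactly one of them (at C4') is methylated, and ring B must carry the methyl group at C6 and the bridge at C8 rather than the reverse. The strategy rests on the strict alternation of oxygen and carbon substituents around ring A. C2'(O), C3'(C), C4'(O) and C5'(C) correspond to the ester carbon, α-carbon, β-alkoxy carbon and γ-carbon of a β-alkoxy enoate turned into a 1,3-dioxygenated diene. C6'(O) and C1'(acyl) correspond to the two alkyne carbons of a β-alkoxy ynone.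

## Retrosynthetic reasoning

**Endgame, 21 from 20 from 19.** The target 21 is reached by removing protecting groups only. The oxygen at C6' of 20 carries an ethyl group, which sits ortho to the isobutyryl ketone and can be removed by chelation-assisted Lewis-acid dealkylation; the C4' methoxy group is para to that ketone and cannot chelate. The two ring B phenols of 19 are benzyl ethers, removed by hydrogenolysis. Hydrogenolysis comes first so that the Lewis acid in the last step meets no benzyl ether.

**Key disconnection, 19 to 13 and 17 through 18.** Ring A of 19 is cut at C5'–C6' and C1'–C2'. This is the only cut that delivers all six substituents of ring A in one operation with the oxygen pattern already differentiated: methoxy at C4' from the diene, ethoxy at C6' and the isobutyryl group from the ynone 17, and the C2' hydroxyl from the ketene acetal carbon of 13. The forward reaction has to join the nucleophilic diene terminus to the alkoxy-bearing alkyne carbon and the ketene acetal carbon to the acyl-bearing alkyne carbon, giving cycloadduct 18, and then aromatise across the mixed ketal.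

**Diene 13 from 12 from 11.** The diene is the O-silylated dienolate of the β-methoxy enoate 12, obtained by removing a γ-proton. The chromanone C3 protons of 12 are of similar acidity, so the base cannot be expected to discriminate. The ketone is therefore deliberately enolised as well and carried through the key step as its silyl enol ether, which the acidic work-up returns to the ketone. Enoate 12 comes from O-methylation of the β-keto ester 11.

**β-Keto ester 11 from 9 and 10.** The bond between the bridging CH2 and the future C3' is made by C-alkylation of methyl 3-oxopentanoate 10 with the benzylic bromide 9. This puts the whole of ring B and ring C on the diene before the key step, so nothing but deprotection follows the ring-forming event.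

**Bromide 9 back to chromanone 4 (9 from 8 from 7 from 6 from 4).** The bromide comes from alcohol 8 and this from aldehyde 7. The aldehyde carbon is introduced as a formyl group at C8 of 4, the only unsubstituted ring carbon, while the phenols are still free and the ring is most nucleophilic (product 6, via iminium salt 5). Benzylation to 7 follows.

**Chromanone 4 from 1 and 2 through 3.** Ring C is annulated onto 2,4,6-trihydroxytoluene 1 with 3-methylbut-2-enoic acid 2 by C-acylation to the open enone 3 and oxa-Michael closure. The two free ring carbons of 1 are equivalent, so the acylation is unambiguous. The direction of ring closure decides whether the methyl group ends at C6 (wanted) or C8, and this is the one selectivity question outside the key step.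

**Ynone 17 from 16 from 14 and 15.** The dienophile is cut at the carbinol carbon: metallated ethoxyacetylene 14 adds to isobutyraldehyde 15, and the propargylic alcohol 16 is oxidised under neutral conditions.

## Alternatives that were turned down

**Alternative 1:** Ring B is cut at C8–C8a and C5–C4a, and ring C is supplied intact as the bromopyranone A3. The partner is the 1-methoxy-1,3-bis(trimethylsiloxy) diene A2, which carries the C6 methyl group on its C2 and the complete, benzyl-protected ring A on its terminus. The forward step is a [4+2] cycloaddition followed by dehydrobromination and 1,4-elimination across the ketal, giving A1 with both ring B phenols free.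
- For: the ring oxygen of A3 ends next to C8 by construction, so the orientation of ring B is never in doubt. On this point the alternative is stronger than the chosen route, whose step 1 depends on a selective ring closure.
- Against: A3 is a cyclic, trisubstituted β-alkoxy enone whose donor oxygen sits on the carbon that must accept the diene terminus; that terminus is itself substituted by the bulky arylmethyl group; and two eliminations are needed for aromatisation. Making A2 requires double enolisation and silylation next to the enolisable isobutyryl ketone of ring A. Ring A has to be built beforehand by classical phloroglucinol chemistry.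
- Comparison: the step count is similar. The chosen route offers a linear, unhindered alkyne as dienophile, one elimination, and a ring A whose six substituents all arrive in the key step. Its regiochemical risk is confined to the first step, where material is cheapest.

**Alternative 2:** Ring A is cut at C2'–C3' and C4'–C5'. In a Danheiser benzannulation the cyclobutenone A5 opens to a vinylketene that adds to the alkynyl methyl ether A6; the resulting vinylcyclobutenone opens and recloses to the phenol A4.
- For: the ketene/ynol ether polarity places the methoxy group as reliably as the chosen cycloaddition does, and the annulation is thermal and neutral with no strong base near ring C. In the robustness of the ring-forming event itself it is at least equal.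
- Against: A4 lacks the isobutyryl group. C1' must be acylated afterwards by Friedel–Crafts or Fries chemistry under Lewis acid, in the presence of two benzyl ethers and an acid-labile diarylmethane, and with a free C2' hydroxyl that competes by O-acylation. A6 needs an ynol ether attached to ring B through strongly basic acetylide chemistry, and A5 is a multistep reagent.
- Comparison: the chosen route installs the acyl group in the cycloaddition and leaves only two deprotections after the key step; the alternative leaves a C–C bond formation plus deprotections.

**Alternative 3:** Ring C is cut at O1–C8a, C4–C4a and O1–C2. Fluoride-induced unmasking of the C4a–C8a aryne from the silyl triflate A8 is followed by addition of the carboxylate of 2 through oxygen at C8a, acyl shift to C4a and oxa-Michael closure, giving A7.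
- For: three bonds form in one cascade and ring C closes regiospecifically, the C5 benzyloxy group directing the oxygen nucleophile to C8a. On ring B orientation this is stronger than the chosen route.
- Against: both hexasubstituted rings and the bridge must already be in place. A8 is a pentasubstituted ortho-silylaryl triflate whose preparation needs exactly the oxygen differentiation on ring B that the cascade is meant to avoid. The aryne is flanked on both sides, so the addition is hindered. Four benzyl ethers must come off at the end.
- Comparison: the key step forms no carbocycle and leaves the substitution problem of ring A to classical chemistry, with a longer linear sequence. The chosen route spends its key step on the harder ring.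

Key step: step 11

## Route

Step 1
Reactants: 1 2,4,6-trihydroxytoluene; 2 3-methylbut-2-enoic acid
Product: 4 5,7-dihydroxy-2,2,6-trimethylchroman-4-one, via open-chain aryl enone 3 (not isolated)
Conditions: BF3·OEt2 (neat), 70 °C; chromatography
Reagents that add atoms: none
Why: Friedel–Crafts C-acylation at one of the two equivalent free ring carbons of 1 gives 3, whose enone is closed by 6-endo oxa-Michael addition of an ortho-hydroxyl. The hydroxyl buttressed by the methyl group should hold the hydrogen bond to the ketone, so the other ortho-hydroxyl should add and place the methyl group at C6; material from closure the other way is removed here.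

Step 2
Reactants: 4 5,7-dihydroxy-2,2,6-trimethylchroman-4-one
Product: 6 5,7-dihydroxy-2,2,6-trimethyl-4-oxochromane-8-carbaldehyde, via aryl iminium chloride 5 (not isolated)
Conditions: POCl3, DMF, EtOAc, 0 °C → rt; then H2O, NaOAc, 40 °C
Reagents that add atoms: N,N-dimethylformamide CN(C)C=O; water O
Why: Vilsmeier–Haack formylation at C8, the only unsubstituted ring carbon, which is activated by three oxygen substituents. At room temperature the free-phenol ring should react far faster than the ketone α-methylene, which needs heating to be attacked.

Step 3
Reactants: 6 5,7-dihydroxy-2,2,6-trimethyl-4-oxochromane-8-carbaldehyde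
Product: 7 5,7-bis(benzyloxy)-2,2,6-trimethyl-4-oxochromane-8-carbaldehyde
Conditions: BnBr, K2CO3, Bu4NI (cat.), DMF, rt → 50 °C
Reagents that add atoms: benzyl bromide BrCc1ccccc1
Why: Williamson etherification of both phenols; each is hydrogen-bonded to a carbonyl group, hence the dipolar solvent and mild warming. Carbonate is too weak to enolise C3 appreciably, so ring C should stay closed.

Step 4
Reactants: 7 5,7-bis(benzyloxy)-2,2,6-trimethyl-4-oxochromane-8-carbaldehyde
Product: 8 5,7-bis(benzyloxy)-8-(hydroxymethyl)-2,2,6-trimethylchroman-4-one
Conditions: NaBH4, THF–MeOH, 0 °C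
Reagents that add atoms: none
Why: Chemoselective borohydride reduction of the aldehyde; the C4 ketone receives electron density from three ring oxygens and is much less electrophilic at 0 °C.

Step 5
Reactants: 8 5,7-bis(benzyloxy)-8-(hydroxymethyl)-2,2,6-trimethylchroman-4-one
Product: 9 5,7-bis(benzyloxy)-8-(bromomethyl)-2,2,6-trimethylchroman-4-one
Conditions: PBr3, CH2Cl2, 0 °C; used crude at once
Reagents that add atoms: phosphorus tribromide BrP(Br)Br
Why: Standard conversion of a benzylic alcohol into the bromide. The ring oxygens are cross-conjugated with the C4 ketone, which tempers ionisation of the bromide, but it is still used without storage.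

Step 6
Reactants: 9 5,7-bis(benzyloxy)-8-(bromomethyl)-2,2,6-trimethylchroman-4-one; 10 methyl 3-oxopentanoate
Product: 11 methyl 2-{[5,7-bis(benzyloxy)-2,2,6-trimethyl-4-oxochroman-8-yl]methyl}-3-oxopentanoate (racemic)
Conditions: NaH, 10 (2 equiv), THF, 0 °C → rt
Reagents that add atoms: none
Why: C-alkylation of a β-keto ester sodium enolate with a soft benzylic bromide; excess 10 suppresses dialkylation. The new stereocentre is racemic and becomes sp2 in the next step.

Step 7
Reactants: 11 methyl 2-{[5,7-bis(benzyloxy)-2,2,6-trimethyl-4-oxochroman-8-yl]methyl}-3-oxopentanoate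
Product: 12 methyl 2-{[5,7-bis(benzyloxy)-2,2,6-trimethyl-4-oxochroman-8-yl]methyl}-3-methoxypent-2-enoate (E/Z mixture)
Conditions: Cs2CO3, Me2SO4, DMF, 0 °C → rt
Reagents that add atoms: dimethyl sulfate COS(=O)(=O)OC
Why: O-alkylation of the caesium enolate with a hard methylating agent in a dipolar aprotic solvent; C-methylation would build a quaternary carbon next to the bulky arylmethyl group and is disfavoured. Carbonate deprotonates only the β-keto ester, and the alkene geometry is of no consequence.

Step 8
Reactants: 12 methyl 2-{[5,7-bis(benzyloxy)-2,2,6-trimethyl-4-oxochroman-8-yl]methyl}-3-methoxypent-2-enoate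
Product: 13 5,7-bis(benzyloxy)-8-{2-[methoxy(trimethylsilyloxy)methylidene]-3-methoxypent-3-en-1-yl}-2,2,6-trimethyl-4-(trimethylsilyloxy)-2H-chromene (geometry mixture)
Conditions: LiN(iPr)2 (2.5 equiv), THF, −78 °C; then Me3SiCl, −78 → 0 °C; filtration under argon, no aqueous work-up
Reagents that add atoms: chlorotrimethylsilane C[Si](C)(C)Cl
Why: γ-Deprotonation of a β-alkoxy enoate and O-silylation of the dienolate is the standard route to 1-alkoxy-1-siloxy dienes. The C3 protons of ring C are of similar acidity, so both sites are deprotonated on purpose and the ketone is masked as its silyl enol ether. At −78 °C the C3 enolate should be trapped before it can open ring C.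

Step 9
Reactants: 14 ethoxyacetylene; 15 isobutyraldehyde
Product: 16 1-ethoxy-4-methylpent-1-yn-3-ol (racemic)
Conditions: n-BuLi, THF, −78 °C; then 15; aq. NaHCO3 work-up
Reagents that add atoms: none
Why: 1,2-Addition of the lithiated ynol ether to the aldehyde; the carbinol stereocentre is racemic and is destroyed in step 10. The work-up is kept neutral because alkoxyethynyl carbinols rearrange to acrylates in acid (Meyer–Schuster).

Step 10
Reactants: 16 1-ethoxy-4-methylpent-1-yn-3-ol
Product: 17 1-ethoxy-4-methylpent-1-yn-3-one
Conditions: MnO2, CH2Cl2, rt; used freshly prepared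
Reagents that add atoms: none
Why: Heterogeneous MnO2 oxidation of a propargylic alcohol under neutral conditions, which the acid-sensitive ynol ether should tolerate.

Step 11
Reactants: 13 bis-silylated diene; 17 1-ethoxy-4-methylpent-1-yn-3-one
Product: 19 1-{3-[(5,7-bis(benzyloxy)-2,2,6-trimethyl-4-oxochroman-8-yl)methyl]-6-ethoxy-2-hydroxy-4-methoxy-5-methylphenyl}-2-methylpropan-1-one, via cyclohexa-1,4-diene cycloadduct 18 (not isolated)
Conditions: PhMe, 80 °C, sealed tube; then 1 M HCl, THF, rt
Reagents that add atoms: none
Why: The diene 13 is a vinylogous ketene acetal whose largest HOMO coefficient sits on the methyl-bearing terminus (future C5'); this carbon attacks the ethoxy-bearing β-carbon of ynone 17 (future C6') and the ketene acetal carbon (future C2') bonds to the α-carbon (future C1'), either in one asynchronous [4+2] event or as Mukaiyama–Michael addition followed by closure of the allenolate onto the oxocarbenium ion. The closest known reaction type is the Diels–Alder aromatisation of 1-alkoxy-1-siloxy dienes with acetylenic ketones and esters to resorcinol derivatives. Ring A is closed as a six-membered carbocycle by the second of the two new C–C bonds (concerted [4+2], or 6-exo closure if stepwise), giving the cyclohexa-1,4-diene 18. Aqueous acid then cleaves the silyl group of the mixed ketal, the hemiketal expels its methoxy group and the dienone tautomerises, so C2' ends as a free phenol and C4' keeps its methoxy group; the silyl enol ether of ring C returns to the ketone in the same work-up. No stereocentre survives, because both sp3 carbons of 18 become aromatic. The step needs regioselectivity (ethoxy ortho and methoxy para to the isobutyryl group), which the matched polarity of diene terminus and push–pull ynone secures, and chemoselectivity for the diene over the silyl enol ether of ring C, which the much higher nucleophilicity of the ketene acetal secures under purely thermal conditions. The temperature is held at 80 °C or below because ethyl ynol ethers can fragment by retro-ene loss of ethylene on stronger heating.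

Step 12
Reactants: 19 key-step product
Product: 20 6'-O-ethylmallopallidol
Conditions: H2 (1 atm), Pd/C, EtOAc–MeOH, rt
Reagents that add atoms: none
Why: Hydrogenolysis of the two aryl benzyl ethers; the hindered, hydrogen-bonded aryl ketones and the diarylmethane should survive at atmospheric pressure. It is done before the Lewis-acid step so that no benzyl ether is exposed to BCl3.

Step 13
Reactants: 20 6'-O-ethylmallopallidol
Product: 21 mallopallidol
Conditions: BCl3 (excess), CH2Cl2, −78 → 0 °C; then H2O
Reagents that add atoms: none
Why: Chelation-controlled dealkylation: boron bridging the isobutyryl oxygen and the ortho ether oxygen activates the ethyl group for attack by chloride. The C4' methoxy group is para to the ketone, cannot chelate and should be retained; excess reagent is needed because the free phenols bind boron.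

## Compound list

1 | 2,4,6-trihydroxytoluene | Cc1c(O)cc(O)cc1O | starting material
2 | 3-methylbut-2-enoic acid | CC(C)=CC(=O)O | starting material
3 | 3-methyl-1-(2,4,6-trihydroxy-3-methylphenyl)but-2-en-1-one | CC(C)=CC(=O)c1c(O)cc(O)c(C)c1O | intermediate (not isolated)
4 | 5,7-dihydroxy-2,2,6-trimethylchroman-4-one | Cc1c(O)cc2OC(C)(C)CC(=O)c2c1O | intermediate
5 | N-[(5,7-dihydroxy-2,2,6-trimethyl-4-oxochroman-8-yl)methylidene]-N-methylmethanaminium chloride | C[N+](C)=Cc1c(O)c(C)c(O)c2c1OC(C)(C)CC2=O.[Cl-] | intermediate (not isolated)
6 | 5,7-dihydroxy-2,2,6-trimethyl-4-oxochromane-8-carbaldehyde | Cc1c(O)c(C=O)c2OC(C)(C)CC(=O)c2c1O | intermediate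
7 | 5,7-bis(benzyloxy)-2,2,6-trimethyl-4-oxochromane-8-carbaldehyde | Cc1c(OCc2ccccc2)c(C=O)c2OC(C)(C)CC(=O)c2c1OCc1ccccc1 | intermediate
8 | 5,7-bis(benzyloxy)-8-(hydroxymethyl)-2,2,6-trimethylchroman-4-one | Cc1c(OCc2ccccc2)c(CO)c2OC(C)(C)CC(=O)c2c1OCc1ccccc1 | intermediate
9 | 5,7-bis(benzyloxy)-8-(bromomethyl)-2,2,6-trimethylchroman-4-one | Cc1c(OCc2ccccc2)c(CBr)c2OC(C)(C)CC(=O)c2c1OCc1ccccc1 | intermediate
10 | methyl 3-oxopentanoate | CCC(=O)CC(=O)OC | starting material
11 | methyl 2-{[5,7-bis(benzyloxy)-2,2,6-trimethyl-4-oxochroman-8-yl]methyl}-3-oxopentanoate (racemic) | CCC(=O)C(Cc1c(OCc2ccccc2)c(C)c(OCc2ccccc2)c2c1OC(C)(C)CC2=O)C(=O)OC | intermediate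
12 | methyl 2-{[5,7-bis(benzyloxy)-2,2,6-trimethyl-4-oxochroman-8-yl]methyl}-3-methoxypent-2-enoate (E/Z mixture) | CCC(OC)=C(Cc1c(OCc2ccccc2)c(C)c(OCc2ccccc2)c2c1OC(C)(C)CC2=O)C(=O)OC | intermediate
13 | 5,7-bis(benzyloxy)-8-{2-[methoxy(trimethylsilyloxy)methylidene]-3-methoxypent-3-en-1-yl}-2,2,6-trimethyl-4-(trimethylsilyloxy)-2H-chromene (geometry mixture) | COC(O[Si](C)(C)C)=C(Cc1c(OCc2ccccc2)c(C)c(OCc2ccccc2)c2c1OC(C)(C)C=C2O[Si](C)(C)C)C(OC)=CC | intermediate
14 | ethoxyacetylene | C#COCC | starting material
15 | isobutyraldehyde | CC(C)C=O | starting material
16 | 1-ethoxy-4-methylpent-1-yn-3-ol (racemic) | CCOC#CC(O)C(C)C | intermediate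
17 | 1-ethoxy-4-methylpent-1-yn-3-one | CCOC#CC(=O)C(C)C | intermediate
18 | 1-[5-{[5,7-bis(benzyloxy)-2,2,6-trimethyl-4-(trimethylsilyloxy)-2H-chromen-8-yl]methyl}-2-ethoxy-4,6-dimethoxy-3-methyl-6-(trimethylsilyloxy)cyclohexa-1,4-dien-1-yl]-2-methylpropan-1-one (diastereomer mixture) | COC1(O[Si](C)(C)C)C(Cc2c(OCc3ccccc3)c(C)c(OCc3ccccc3)c3c2OC(C)(C)C=C3O[Si](C)(C)C)=C(OC)C(C)C(OCC)=C1C(=O)C(C)C | intermediate (not isolated)
19 | 1-{3-[(5,7-bis(benzyloxy)-2,2,6-trimethyl-4-oxochroman-8-yl)methyl]-6-ethoxy-2-hydroxy-4-methoxy-5-methylphenyl}-2-methylpropan-1-one | COc1c(C)c(OCC)c(C(=O)C(C)C)c(O)c1Cc1c(OCc2ccccc2)c(C)c(OCc2ccccc2)c2c1OC(C)(C)CC2=O | intermediate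
20 | 6'-O-ethylmallopallidol | COc1c(C)c(OCC)c(C(=O)C(C)C)c(O)c1Cc1c(O)c(C)c(O)c2c1OC(C)(C)CC2=O | intermediate
21 | mallopallidol | COc1c(C)c(O)c(C(=O)C(C)C)c(O)c1Cc1c(O)c(C)c(O)c2c1OC(C)(C)CC2=O | target

## Step count and least certain steps

Total step count: 13. Longest linear sequence: 11 steps (steps 1–8 and 11–13); the ynone branch (steps 9–10) has two steps.

**Step 11 (key step).** The cycloaddition may be too slow: the ethoxy donor lowers the electrophilicity of the alkyne and the diene is fully substituted and carries a bulky arylmethyl group. Protodesilylation of the ketene acetal, [2+2] addition or thermal fragmentation of the ynol ether could then outrun ring formation. Fallback: give up the cycloaddition and join the two rings by Friedel–Crafts alkylation, setting out from 1 and 8 and returning at 21. Compound 1 is C-acylated with isobutyryl chloride and AlCl3 to 2-methyl-1-(2,4,6-trihydroxy-3-methylphenyl)propan-1-one F1. The hydroxyl para to the ketone, the only one not hydrogen-bonded, is methylated (Me2SO4, K2CO3, acetone) to 1-(2,6-dihydroxy-4-methoxy-3-methylphenyl)-2-methylpropan-1-one F2. The one free ring carbon of F2 is alkylated by the benzylic cation from alcohol 8 (catalytic BF3·OEt2, CH2Cl2, 0 °C) to give 5,7-di-O-benzylmallopallidol F3, and hydrogenolysis over Pd/C gives 21.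

**Step 1.** Ring closure may take place through the hydroxyl next to the methyl group, and under the acidic conditions ring C may open and reclose (Wessely–Moser-type equilibration), leaving a mixture of orientations that is hard to separate. Fallback: fix the orientation by a protecting group, setting out from 1 and returning at 6. Vilsmeier–Haack formylation of 1 gives 2,4,6-trihydroxy-3-methylbenzaldehyde F4. The hydroxyl para to the formyl group is methylated selectively (Me2SO4, K2CO3, acetone) to 2,6-dihydroxy-4-methoxy-3-methylbenzaldehyde F5. Acylation with 2 (BF3·OEt2, 70 °C) at the single free ring carbon can now be followed by closure through only one ortho-hydroxyl, giving 7-hydroxy-5-methoxy-2,2,6-trimethyl-4-oxochromane-8-carbaldehyde F6. BCl3 (CH2Cl2, −78 → 0 °C) then cleaves the methyl ether chelated to the C4 ketone and delivers 6.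

**Step 8.** Deprotonation may be incomplete or unselective between the γ-position and C3 of ring C, or the C3 enolate may expel the ring oxygen and open ring C before it is silylated. Fallback: mask the ketone first under soft enolisation, setting out from 12 and returning at 19. Triisopropylsilyl triflate and Et3N (CH2Cl2, 0 °C) convert 12 into the triisopropylsilyl enol ether F7. One equivalent of LiN(iPr)2 followed by Me3SiCl then gives the mixed-silyl diene F8, which is taken through the conditions of step 11 with 17, followed by aqueous HCl in THF, to give 19.

**Step 7.** Methylation may occur on carbon instead of oxygen, giving a quaternary keto ester that cannot form the diene. Fallback: make the enol ether by an acid-catalysed route, setting out from 11 and returning at 12. Trimethyl orthoformate with catalytic TsOH in MeOH converts the ketone of 11 into the dimethyl ketal F9 (the deactivated ring C ketone should not react). Elimination with Me3SiOTf and iPr2NEt (CH2Cl2, 0 °C) followed by mild aqueous work-up gives 12.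

**Step 13.** Dealkylation may stall because the ketone is already held in a boron chelate with the C2' oxygen; forcing it could cleave the C4' methyl ether or the diarylmethane. Fallback: replace the ethyl group by a benzyl group from the start, setting out from 15 and 13 and returning at 21. Benzyl alcohol and trichloroethylene (KH, THF) give benzyl (E)-1,2-dichlorovinyl ether F10. Two equivalents of n-BuLi at −78 °C convert F10 into the lithiated benzyloxyalkyne, which adds to 15 to give 1-(benzyloxy)-4-methylpent-1-yn-3-ol F11. MnO2 oxidation gives 1-(benzyloxy)-4-methylpent-1-yn-3-one F12. Cycloaddition of F12 with 13 under the conditions of step 11 gives the tribenzyl ether F13, and a single hydrogenolysis over Pd/C gives 21.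

## Further compounds

F1 | step 11 | 2-methyl-1-(2,4,6-trihydroxy-3-methylphenyl)propan-1-one | CC(C)C(=O)c1c(O)cc(O)c(C)c1O
F2 | step 11 | 1-(2,6-dihydroxy-4-methoxy-3-methylphenyl)-2-methylpropan-1-one | COc1cc(O)c(C(=O)C(C)C)c(O)c1C
F3 | step 11 | 5,7-di-O-benzylmallopallidol | COc1c(C)c(O)c(C(=O)C(C)C)c(O)c1Cc1c(OCc2ccccc2)c(C)c(OCc2ccccc2)c2c1OC(C)(C)CC2=O
F4 | step 1 | 2,4,6-trihydroxy-3-methylbenzaldehyde | Cc1c(O)cc(O)c(C=O)c1O
F5 | step 1 | 2,6-dihydroxy-4-methoxy-3-methylbenzaldehyde | COc1cc(O)c(C=O)c(O)c1C
F6 | step 1 | 7-hydroxy-5-methoxy-2,2,6-trimethyl-4-oxochromane-8-carbaldehyde | COc1c(C)c(O)c(C=O)c2OC(C)(C)CC(=O)c12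
F7 | step 8 | methyl 2-{[5,7-bis(benzyloxy)-2,2,6-trimethyl-4-(triisopropylsilyloxy)-2H-chromen-8-yl]methyl}-3-methoxypent-2-enoate (E/Z mixture) | CCC(OC)=C(Cc1c(OCc2ccccc2)c(C)c(OCc2ccccc2)c2c1OC(C)(C)C=C2O[Si](C(C)C)(C(C)C)C(C)C)C(=O)OC
F8 | step 8 | 5,7-bis(benzyloxy)-8-{2-[methoxy(trimethylsilyloxy)methylidene]-3-methoxypent-3-en-1-yl}-2,2,6-trimethyl-4-(triisopropylsilyloxy)-2H-chromene (geometry mixture) | COC(O[Si](C)(C)C)=C(Cc1c(OCc2ccccc2)c(C)c(OCc2ccccc2)c2c1OC(C)(C)C=C2O[Si](C(C)C)(C(C)C)C(C)C)C(OC)=CC
F9 | step 7 | methyl 2-{[5,7-bis(benzyloxy)-2,2,6-trimethyl-4-oxochroman-8-yl]methyl}-3,3-dimethoxypentanoate (racemic) | CCC(OC)(OC)C(Cc1c(OCc2ccccc2)c(C)c(OCc2ccccc2)c2c1OC(C)(C)CC2=O)C(=O)OC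
F10 | step 13 | benzyl (E)-1,2-dichlorovinyl ether | Cl/C=C(/Cl)OCc1ccccc1
F11 | step 13 | 1-(benzyloxy)-4-methylpent-1-yn-3-ol (racemic) | CC(C)C(O)C#COCc1ccccc1
F12 | step 13 | 1-(benzyloxy)-4-methylpent-1-yn-3-one | CC(C)C(=O)C#COCc1ccccc1
F13 | step 13 | 1-{6-(benzyloxy)-3-[(5,7-bis(benzyloxy)-2,2,6-trimethyl-4-oxochroman-8-yl)methyl]-2-hydroxy-4-methoxy-5-methylphenyl}-2-methylpropan-1-one | COc1c(C)c(OCc2ccccc2)c(C(=O)C(C)C)c(O)c1Cc1c(OCc2ccccc2)c(C)c(OCc2ccccc2)c2c1OC(C)(C)CC2=O
A1 | alternative 1 | 2',6'-di-O-benzylmallopallidol | COc1c(C)c(OCc2ccccc2)c(C(=O)C(C)C)c(OCc2ccccc2)c1Cc1c(O)c(C)c(O)c2c1OC(C)(C)CC2=O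
A2 | alternative 1 | 1-{2,6-bis(benzyloxy)-4-methoxy-3-[5-methoxy-4-methyl-3,5-bis(trimethylsilyloxy)penta-2,4-dien-1-yl]-5-methylphenyl}-2-methylpropan-1-one (geometry mixture) | COC(O[Si](C)(C)C)=C(C)C(O[Si](C)(C)C)=CCc1c(OC)c(C)c(OCc2ccccc2)c(C(=O)C(C)C)c1OCc1ccccc1
A3 | alternative 1 | 5-bromo-2,2-dimethyl-2,3-dihydro-4H-pyran-4-one | CC1(C)CC(=O)C(Br)=CO1
A4 | alternative 2 | 5,7-bis(benzyloxy)-8-[(4-ethoxy-6-hydroxy-2-methoxy-3-methylphenyl)methyl]-2,2,6-trimethylchroman-4-one | COc1c(C)c(OCC)cc(O)c1Cc1c(OCc2ccccc2)c(C)c(OCc2ccccc2)c2c1OC(C)(C)CC2=O
A5 | alternative 2 | 3-ethoxy-2-methylcyclobut-2-en-1-one | CCOC1=C(C)C(=O)C1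
A6 | alternative 2 | 5,7-bis(benzyloxy)-8-(3-methoxyprop-2-yn-1-yl)-2,2,6-trimethylchroman-4-one | COC#CCc1c(OCc2ccccc2)c(C)c(OCc2ccccc2)c2c1OC(C)(C)CC2=O
A7 | alternative 3 | tetra-O-benzylmallopallidol | COc1c(C)c(OCc2ccccc2)c(C(=O)C(C)C)c(OCc2ccccc2)c1Cc1c(OCc2ccccc2)c(C)c(OCc2ccccc2)c2c1OC(C)(C)CC2=O
A8 | alternative 3 | 3,5-bis(benzyloxy)-2-{[2,6-bis(benzyloxy)-4-methoxy-5-methyl-3-(2-methylpropanoyl)phenyl]methyl}-4-methyl-6-(trimethylsilyl)phenyl trifluoromethanesulfonate | COc1c(C)c(OCc2ccccc2)c(C(=O)C(C)C)c(OCc2ccccc2)c1Cc1c(OCc2ccccc2)c(C)c(OCc2ccccc2)c([Si](C)(C)C)c1OS(=O)(=O)C(F)(F)F
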